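The plan cuts the C3–O bond back to a C3–Si bond tied to the 2''-oxygen of ring D. That oxygen is separated from C3 only by C2'', C1'' and C4. A hydrosilyl group on it can therefore reach C3 of a C2=C3 enol ether solely from the ring D face. One platinum-catalysed syn hydrosilylation makes C3–Si and C2–H, closes a six-membered oxasilacycle, and sets C2 and C3 (2,3-trans, 3,4-cis) from the single C4 stereocentre. The precursor is an enantioenriched tetrabenzyl 2,4-diaryl-4H-chromene carrying an O–SiH(i-Pr)2 group at C2''. It is built by rhodium-catalysed asymmetric arylation of a chalcone followed by cyclodehydration.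

Key step: step 12

Numbering: flavan numbering is used. Ring A is the benzo ring, ring B the 2-aryl group, ring C the pyran, and ring D the 4-aryl group (locants with '').

Assumption: the (1S,4S)-diene is taken to deliver ring A to the si face of Cβ of chalcone 7, the sense it shows with other enones. Both antipodes are sold, so the other one would be used if a first run showed the opposite sense.

Remark: the spatial arrangement at C4 does not change after step 8. Its descriptor switches between R and S only because the CIP rank of ring D depends on the group on O-2''.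

Step 1
Reactants: 1 2-methoxyresorcinol
Product: 3 2,4-dihydroxy-3-methoxybenzaldehyde, via aryl iminium chloride 2 (not isolated)
Conditions: POCl3, DMF, MeCN, 0 °C → rt; then H2O, 50 °C
Reagents that add atoms: N,N-dimethylformamide CN(C)C=O; water O
Why: Vilsmeier–Haack formylation, in which the only activated positions of 1 (C4 and C6, each ortho to one hydroxyl and para to the other) are equivalent, so a single aldehyde should result after hydrolysis of the iminium salt.

Step 2
Reactants: 3 2,4-dihydroxy-3-methoxybenzaldehyde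
Product: 4 4-(benzyloxy)-2-hydroxy-3-methoxybenzaldehyde
Conditions: BnBr (1.0 equiv), NaHCO3, MeCN, reflux
Reagents that add atoms: benzyl bromide BrCc1ccccc1
Why: Williamson etherification under weak base, in which the 2-OH is locked in a hydrogen bond to the aldehyde and stays un-ionised, so only the 4-OH should be benzylated.

Step 3
Reactants: 4 4-(benzyloxy)-2-hydroxy-3-methoxybenzaldehyde
Product: 5 2-(allyloxy)-4-(benzyloxy)-3-methoxybenzaldehyde
Conditions: allyl bromide, K2CO3, DMF, 50 °C
Reagents that add atoms: allyl bromide C=CCBr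
Why: Williamson etherification with the stronger base caps the chelated 2-OH as an allyl ether, a small group that tolerates hydroxide, aqueous rhodium catalysis and acid and can later be removed in a basic medium.

Step 4
Reactants: 5 2-(allyloxy)-4-(benzyloxy)-3-methoxybenzaldehyde; 6 1-[3,4-bis(benzyloxy)phenyl]ethanone
Product: 7 (E)-3-[2-(allyloxy)-4-(benzyloxy)-3-methoxyphenyl]-1-[3,4-bis(benzyloxy)phenyl]prop-2-en-1-one
Conditions: KOH, EtOH–THF, rt
Reagents that add atoms: none
Why: Claisen–Schmidt condensation, in which neither partner carries a free phenol or a base-labile group and E1cB loss of water from the aldol gives the conjugated E-enone.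

Step 5
Reactants: 8 4-bromoresorcinol
Product: 9 5-(benzyloxy)-2-bromophenol
Conditions: BnBr (1.0 equiv), K2CO3 (1.1 equiv), acetone, rt
Reagents that add atoms: benzyl bromide BrCc1ccccc1
Why: Williamson mono-etherification, in which the hydroxyl next to bromine is hindered and its phenoxide is the weaker nucleophile, so one equivalent of BnBr should go mainly to the remote OH, with the isomer and the dibenzyl ether removed by chromatography at this cheap stage.

Step 6
Reactants: 9 5-(benzyloxy)-2-bromophenol
Product: 10 4-(benzyloxy)-1-bromo-2-(methoxymethoxy)benzene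
Conditions: MOMCl, i-Pr2NEt, CH2Cl2, 0 °C → rt
Reagents that add atoms: chloromethyl methyl ether COCCl
Why: MOM acetal formation on the remaining phenol installs the one acid-labile group of the route, orthogonal to benzyl and allyl.

Step 7
Reactants: 10 4-(benzyloxy)-1-bromo-2-(methoxymethoxy)benzene
Product: 13 [4-(benzyloxy)-2-(methoxymethoxy)phenyl]boronic acid, via aryllithium 11 (not isolated), via lithium aryltriisopropoxyborate 12 (not isolated)
Conditions: n-BuLi, THF, −78 °C; B(Oi-Pr)3, −78 °C → rt; aq NH4Cl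
Reagents that add atoms: triisopropyl borate CC(C)OB(OC(C)C)OC(C)C; water O
Why: Bromine–lithium exchange followed by borylation and mild hydrolysis is the standard way to arylboronic acids, and the NH4Cl work-up spares the MOM acetal.

Step 8
Reactants: 7 ring D–ring B chalcone; 13 ring A boronic acid (2 equiv)
Product: 14 (3R)-3-[2-(allyloxy)-4-(benzyloxy)-3-methoxyphenyl]-3-[4-(benzyloxy)-2-(methoxymethoxy)phenyl]-1-[3,4-bis(benzyloxy)phenyl]propan-1-one
Conditions: Rh(acac)(C2H4)2 (3 mol %), (1S,4S)-2,5-diphenylbicyclo[2.2.2]octa-2,5-diene (3.3 mol %), KOH (0.5 equiv), dioxane–H2O, 50 °C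
Reagents that add atoms: none
Why: Hayashi–Miyaura asymmetric 1,4-addition, in which the aryl–rhodium species held by the C2-symmetric diene inserts the enone on the face where the aroyl group avoids the ligand phenyl (si face at Cβ), which sets the diarylmethine centre that becomes C4.

Step 9
Reactants: 14 triaryl ketone
Product: 16 (4R)-4-[2-(allyloxy)-4-(benzyloxy)-3-methoxyphenyl]-7-(benzyloxy)-2-[3,4-bis(benzyloxy)phenyl]-4H-chromene, via keto phenol 15 (not isolated)
Conditions: p-TsOH·H2O (0.2 equiv), MeOH–THF, 50 °C; then PhMe, 4 Å MS, 60 °C, Ar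
Reagents that add atoms: none
Why: Acid-catalysed acetal cleavage frees only the ring A phenol, which adds to the ketone and loses water (cyclodehydration) to give the aryl-conjugated enol ether, while benzyl and allyl ethers are inert and C4 is not touched.

Step 10
Reactants: 16 O-allyl 4H-chromene
Product: 17 3-(benzyloxy)-6-{(4S)-7-(benzyloxy)-2-[3,4-bis(benzyloxy)phenyl]-4H-chromen-4-yl}-2-methoxyphenol
Conditions: Pd(PPh3)4 (5 mol %), morpholine (5 equiv), THF, rt; pH 7 buffer work-up, Et3N-deactivated silica
Reagents that add atoms: none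
Why: Tsuji–Trost deallylation, in which zerovalent palladium ionises the aryl allyl ether and morpholine traps the π-allyl complex, so the phenol is released in a basic medium where it cannot add to the enol ether to form the 2,4-bridged ketal.

Step 11
Reactants: 17 free 2''-phenol chromene; 18 chlorodiisopropylsilane
Product: 19 {3-(benzyloxy)-6-[(4R)-7-(benzyloxy)-2-[3,4-bis(benzyloxy)phenyl]-4H-chromen-4-yl]-2-methoxyphenoxy}di(propan-2-yl)silane
Conditions: imidazole, DMF, 0 °C → rt
Reagents that add atoms: none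
Why: Silylation of a phenol with a chlorosilane and imidazole (substitution at silicon), where the isopropyl groups make the aryloxy(hydrido)silane robust enough for filtration through deactivated silica, which also removes phosphine traces that would poison platinum.

Step 12
Reactants: 19 2''-O-diisopropylsilyl (Si–H) 4H-chromene
Product: 20 (2R,3S,4R)-tetrabenzyl flavan bridged from C3 to O-2'' by Si(i-Pr)2 (cis-fused oxasilacycle; Si cis to ring D; ring B trans to Si)
Conditions: Pt2[(CH2=CHSiMe2)2O]3 (2.5 mol %), PhMe (0.02 M), 60 °C, Ar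
Reagents that add atoms: none
Why: Proposed new method: oxidative addition of the tethered Si–H bond to zerovalent platinum, coordination of C2=C3, migratory insertion that puts H on C2 and Pt on C3, and C–Si reductive elimination (Chalk–Harrod cycle) place Si and H on one and the same face. The closest known reaction type is the platinum-catalysed intramolecular hydrosilylation of hydrosilyl ethers of allylic and homoallylic alcohols and of α-hydroxy enol ethers, whereas a phenol-anchored tether and a 2-aryl-4H-chromene enol ether have not been used. The one new ring (Si, O, C2'', C1'', C4, C3) closes in the 6-exo mode, since the 7-endo alternative would put silicon on the fully substituted C2 and run against the normal β-silylation of enol ethers. C3 is controlled by the C4 stereocentre through the tether, because the short O–Si link lets silicon reach only the face on which ring D stands, so Si ends up cis to ring D. C2 is controlled by the syn stereospecificity of the addition, so H-2 is cis to silicon and ring B is trans to it. The step needs the intramolecular path to beat intermolecular addition and alkene migration: dilution and the bulky isopropyl groups secure the first, and the position of H-4 on the face opposite to platinum (no syn β-hydride at C4) secures the second.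

Step 13
Reactants: 20 oxasilacycle
Product: 21 (2R,3S,4S)-7-(benzyloxy)-4-[4-(benzyloxy)-2-hydroxy-3-methoxyphenyl]-2-[3,4-bis(benzyloxy)phenyl]-3,4-dihydro-2H-chromen-3-ol
Conditions: 30% H2O2, KF, KHCO3, THF–MeOH, 40 °C
Reagents that add atoms: hydrogen peroxide OO
Why: Tamao–Fleming oxidation, in which hydroperoxide adds to the fluoride-activated aryloxysilane and C3 migrates from Si to O with retention, after which the Si–O bonds hydrolyse and free both the 3-OH and the ring D phenol.

Step 14
Reactants: 21 tetrabenzyl flavan-3-ol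
Product: 22 4β-(2,4-dihydroxy-3-methoxyphenyl)fisetinidol, (2R,3S,4S)-4-(2,4-dihydroxy-3-methoxyphenyl)-2-(3,4-dihydroxyphenyl)-3,4-dihydro-2H-chromene-3,7-diol
Conditions: H2 (1 atm), 10% Pd/C, THF–MeOH, rt
Reagents that add atoms: none
Why: Catalytic hydrogenolysis of the four benzyl ethers under neutral conditions, routine for benzylated flavan-3-ols, leaves the three stereocentres and the C2–O1 bond alone and avoids the base to which the free phenolic target is sensitive.

Compound list
1 | 2-methoxyresorcinol | COc1c(O)cccc1O | starting material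
2 | [(2,4-dihydroxy-3-methoxyphenyl)methylidene]dimethylammonium chloride | COc1c(O)ccc(C=[N+](C)C)c1O.[Cl-] | intermediate
3 | 2,4-dihydroxy-3-methoxybenzaldehyde | COc1c(O)ccc(C=O)c1O | intermediate
4 | 4-(benzyloxy)-2-hydroxy-3-methoxybenzaldehyde | COc1c(OCc2ccccc2)ccc(C=O)c1O | intermediate
5 | 2-(allyloxy)-4-(benzyloxy)-3-methoxybenzaldehyde | COc1c(OCc2ccccc2)ccc(C=O)c1OCC=C | intermediate
6 | 1-[3,4-bis(benzyloxy)phenyl]ethanone | CC(=O)c1ccc(OCc2ccccc2)c(OCc2ccccc2)c1 | starting material
7 | (E)-3-[2-(allyloxy)-4-(benzyloxy)-3-methoxyphenyl]-1-[3,4-bis(benzyloxy)phenyl]prop-2-en-1-one | COc1c(OCc2ccccc2)ccc(/C=C/C(=O)c2ccc(OCc3ccccc3)c(OCc3ccccc3)c2)c1OCC=C | intermediate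
8 | 4-bromoresorcinol | Oc1ccc(Br)c(O)c1 | starting material
9 | 5-(benzyloxy)-2-bromophenol | Oc1cc(OCc2ccccc2)ccc1Br | intermediate
10 | 4-(benzyloxy)-1-bromo-2-(methoxymethoxy)benzene | COCOc1cc(OCc2ccccc2)ccc1Br | intermediate
11 | [4-(benzyloxy)-2-(methoxymethoxy)phenyl]lithium | [Li]c1ccc(OCc2ccccc2)cc1OCOC | intermediate
12 | lithium [4-(benzyloxy)-2-(methoxymethoxy)phenyl]triisopropoxyborate | [Li+].COCOc1cc(OCc2ccccc2)ccc1[B-](OC(C)C)(OC(C)C)OC(C)C | intermediate
13 | [4-(benzyloxy)-2-(methoxymethoxy)phenyl]boronic acid | COCOc1cc(OCc2ccccc2)ccc1B(O)O | intermediate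
14 | (3R)-3-[2-(allyloxy)-4-(benzyloxy)-3-methoxyphenyl]-3-[4-(benzyloxy)-2-(methoxymethoxy)phenyl]-1-[3,4-bis(benzyloxy)phenyl]propan-1-one | O=C(c1ccc(OCc2ccccc2)c(OCc2ccccc2)c1)C[C@H](c1ccc(OCc2ccccc2)cc1OCOC)c1ccc(OCc2ccccc2)c(OC)c1OCC=C | intermediate
15 | (3R)-3-[2-(allyloxy)-4-(benzyloxy)-3-methoxyphenyl]-3-[4-(benzyloxy)-2-hydroxyphenyl]-1-[3,4-bis(benzyloxy)phenyl]propan-1-one | O=C(c1ccc(OCc2ccccc2)c(OCc2ccccc2)c1)C[C@H](c1ccc(OCc2ccccc2)cc1O)c1ccc(OCc2ccccc2)c(OC)c1OCC=C | intermediate
16 | (4R)-4-[2-(allyloxy)-4-(benzyloxy)-3-methoxyphenyl]-7-(benzyloxy)-2-[3,4-bis(benzyloxy)phenyl]-4H-chromene | COc1c(OCc2ccccc2)ccc([C@H]2c3ccc(OCc4ccccc4)cc3OC(c3ccc(OCc4ccccc4)c(OCc4ccccc4)c3)=C2)c1OCC=C | intermediate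
17 | 3-(benzyloxy)-6-{(4S)-7-(benzyloxy)-2-[3,4-bis(benzyloxy)phenyl]-4H-chromen-4-yl}-2-methoxyphenol | COc1c(OCc2ccccc2)ccc([C@H]2c3ccc(OCc4ccccc4)cc3OC(c3ccc(OCc4ccccc4)c(OCc4ccccc4)c3)=C2)c1O | intermediate
18 | chlorodiisopropylsilane | CC(C)[SiH](Cl)C(C)C | starting material
19 | {3-(benzyloxy)-6-[(4R)-7-(benzyloxy)-2-[3,4-bis(benzyloxy)phenyl]-4H-chromen-4-yl]-2-methoxyphenoxy}di(propan-2-yl)silane | COc1c(OCc2ccccc2)ccc([C@H]2c3ccc(OCc4ccccc4)cc3OC(c3ccc(OCc4ccccc4)c(OCc4ccccc4)c3)=C2)c1O[SiH](C(C)C)C(C)C | intermediate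
20 | (2R,3S,4R)-tetrabenzyl flavan with C3 and O-2'' bridged by diisopropylsilicon (Si and ring D cis, ring B trans) | COc1c(OCc2ccccc2)ccc([C@H]2c3ccc(OCc4ccccc4)cc3O[C@H](c3ccc(OCc4ccccc4)c(OCc4ccccc4)c3)[C@H]2[Si](C(C)C)(C(C)C)O3)c13 | intermediate
21 | (2R,3S,4S)-7-(benzyloxy)-4-[4-(benzyloxy)-2-hydroxy-3-methoxyphenyl]-2-[3,4-bis(benzyloxy)phenyl]-3,4-dihydro-2H-chromen-3-ol | COc1c(OCc2ccccc2)ccc([C@H]2c3ccc(OCc4ccccc4)cc3O[C@H](c3ccc(OCc4ccccc4)c(OCc4ccccc4)c3)[C@H]2O)c1O | intermediate
22 | 4β-(2,4-dihydroxy-3-methoxyphenyl)fisetinidol, (2R,3S,4S) | COc1c(O)ccc([C@H]2c3ccc(O)cc3O[C@H](c3ccc(O)c(O)c3)[C@H]2O)c1O | target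

Total step count: 14.
Longest linear sequence: 11 steps (steps 1–4 and 8–14).

Steps most likely to fail

1. Step 12. The hindered, trisubstituted enol ether may insert too slowly. Si–H redistribution, dehydrogenative silylation or platinum-induced cleavage of C2–O1 could then take over.
 - The fallback uses known chemistry only, sets out from ketone 14 and comes back at 21.
 - The sodium enolate of 14 (NaN(SiMe3)2, THF, −78 °C) is hydroxylated with (+)-(camphorsulfonyl)oxaziridine. This reagent is chosen by analogy with its (S)-selective hydroxylation of Z-enolates of aryl alkyl ketones. It should give the (2S,3R)-α-hydroxy ketone F1, which places the future C3 oxygen independently of the ring D face.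
 - NaBH4 in THF–MeOH reduces this to the 1,2-diol F2. The new carbinol centre is of no consequence.
 - HCl in MeOH cleaves the MOM acetal and ionises the ring B benzylic alcohol, and the ring A phenol captures the cation. This is the known acid-catalysed closure of 1-aryl-3-(2-hydroxyaryl)propane-1,2-diols to flavan-3-ols. It should favour the 2,3-trans O-allyl flavan-3-ol F3, from which any 2,3-cis isomer is separated.
 - Deallylation as in step 10 (Pd(PPh3)4, morpholine, THF) then gives 21.

2. Step 13. Fluoride- or base-triggered anti β-elimination across C3–C2 expels the ring A phenoxide, as in the cleavage of 2-silylethyl ethers. It may compete with the slow attack of hydroperoxide on the hindered diisopropylsilicon.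
 - The fallback redesigns the tether, sets out from phenol 17 and comes back at 21.
 - 1,1,3,3-Tetramethyldisilazane in PhMe at 50 °C converts 17, without any acid, into the dimethylsilyl ether F4, which is used crude after evaporation.
 - The platinum catalyst of step 12 closes the dimethyl oxasilacycle F5.
 - The unhindered silicon of F5 should be oxidised by H2O2 and KHCO3 in THF–MeOH at rt without fluoride, which removes the trigger for the elimination.

3. Step 8. Protodeboronation of the electron-rich boronic acid may outrun insertion between two ortho-substituted partners, or the facial selectivity may be insufficient.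
 - The fallback replaces catalysis by auxiliary control, sets out from aldehyde 5 and bromide 10 and comes back at 14.
 - Knoevenagel–Doebner condensation of 5 with malonic acid (pyridine, piperidine, 90 °C) gives the (E)-cinnamic acid F6.
 - DCC and DMAP couple F6 with (S)-4-phenyl-1,3-oxazolidin-2-one to give the N-enoyl imide F7.
 - Magnesium in THF turns 10 into the arylmagnesium bromide F8.
 - With CuBr·SMe2 at −40 °C, F8 adds to the magnesium-chelated syn-s-cis imide from the face opposite the auxiliary phenyl group (si face at Cβ). This gives the 3,3-diarylpropanoyl imide F9.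
 - MeNH(OMe)·HCl and AlMe3 in CH2Cl2 convert F9 into the Weinreb amide F10 and release the auxiliary.
 - 4-Bromo-1,2-bis(benzyloxy)benzene and n-BuLi (THF, −78 °C) give 3,4-bis(benzyloxy)phenyllithium F11, which adds once to F10 (Weinreb ketone synthesis) to give 14.

Further compounds
F1 | step 12 | (2S,3R)-3-[2-(allyloxy)-4-(benzyloxy)-3-methoxyphenyl]-3-[4-(benzyloxy)-2-(methoxymethoxy)phenyl]-1-[3,4-bis(benzyloxy)phenyl]-2-hydroxypropan-1-one | O=C(c1ccc(OCc2ccccc2)c(OCc2ccccc2)c1)[C@@H](O)[C@H](c1ccc(OCc2ccccc2)cc1OCOC)c1ccc(OCc2ccccc2)c(OC)c1OCC=C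
F2 | step 12 | (2S,3R)-3-[2-(allyloxy)-4-(benzyloxy)-3-methoxyphenyl]-3-[4-(benzyloxy)-2-(methoxymethoxy)phenyl]-1-[3,4-bis(benzyloxy)phenyl]propane-1,2-diol (C1 epimers) | OC(c1ccc(OCc2ccccc2)c(OCc2ccccc2)c1)[C@@H](O)[C@H](c1ccc(OCc2ccccc2)cc1OCOC)c1ccc(OCc2ccccc2)c(OC)c1OCC=C
F3 | step 12 | (2R,3S,4R)-4-[2-(allyloxy)-4-(benzyloxy)-3-methoxyphenyl]-7-(benzyloxy)-2-[3,4-bis(benzyloxy)phenyl]-3,4-dihydro-2H-chromen-3-ol | COc1c(OCc2ccccc2)ccc([C@H]2c3ccc(OCc4ccccc4)cc3O[C@H](c3ccc(OCc4ccccc4)c(OCc4ccccc4)c3)[C@H]2O)c1OCC=C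
F4 | step 13 | {3-(benzyloxy)-6-[(4R)-7-(benzyloxy)-2-[3,4-bis(benzyloxy)phenyl]-4H-chromen-4-yl]-2-methoxyphenoxy}dimethylsilane | COc1c(OCc2ccccc2)ccc([C@H]2c3ccc(OCc4ccccc4)cc3OC(c3ccc(OCc4ccccc4)c(OCc4ccccc4)c3)=C2)c1O[SiH](C)C
F5 | step 13 | (2R,3S,4R)-tetrabenzyl flavan with C3 and O-2'' bridged by dimethylsilicon | COc1c(OCc2ccccc2)ccc([C@H]2c3ccc(OCc4ccccc4)cc3O[C@H](c3ccc(OCc4ccccc4)c(OCc4ccccc4)c3)[C@H]2[Si](C)(C)O3)c13
F6 | step 8 | (E)-3-[2-(allyloxy)-4-(benzyloxy)-3-methoxyphenyl]prop-2-enoic acid | COc1c(OCc2ccccc2)ccc(/C=C/C(=O)O)c1OCC=C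
F7 | step 8 | (4S)-3-{(E)-3-[2-(allyloxy)-4-(benzyloxy)-3-methoxyphenyl]prop-2-enoyl}-4-phenyl-1,3-oxazolidin-2-one | COc1c(OCc2ccccc2)ccc(/C=C/C(=O)N2[C@@H](c3ccccc3)COC2=O)c1OCC=C
F8 | step 8 | [4-(benzyloxy)-2-(methoxymethoxy)phenyl]magnesium bromide | COCOc1cc(OCc2ccccc2)ccc1[Mg]Br
F9 | step 8 | (4S)-3-{(3R)-3-[2-(allyloxy)-4-(benzyloxy)-3-methoxyphenyl]-3-[4-(benzyloxy)-2-(methoxymethoxy)phenyl]propanoyl}-4-phenyl-1,3-oxazolidin-2-one | O=C(C[C@H](c1ccc(OCc2ccccc2)cc1OCOC)c1ccc(OCc2ccccc2)c(OC)c1OCC=C)N1[C@@H](c2ccccc2)COC1=O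
F10 | step 8 | (3R)-3-[2-(allyloxy)-4-(benzyloxy)-3-methoxyphenyl]-3-[4-(benzyloxy)-2-(methoxymethoxy)phenyl]-N-methoxy-N-methylpropanamide | CON(C)C(=O)C[C@H](c1ccc(OCc2ccccc2)cc1OCOC)c1ccc(OCc2ccccc2)c(OC)c1OCC=C
F11 | step 8 | [3,4-bis(benzyloxy)phenyl]lithium | [Li]c1ccc(OCc2ccccc2)c(OCc2ccccc2)c1
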